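**Retrosynthetic overview**
1. Target 12 ⇐ aryl bromide 11 by Pd-catalysed hydroxylation; the bromine is carried as the masked phenol, so no protecting group is needed.
2. 11 ⇐ acyclic epoxy cinnamyl ether 8 by a one-pot Cp2TiCl radical/polar cascade: ring A closes first (C–C bond, 5-exo radical cyclisation), then ring B (C–O bond, benzylic cation capture); three stereocentres are set from the one carbinol centre.
3. 8 ⇐ epoxy alcohol 4 + cinnamyl bromide 7 (Williamson ether synthesis).
4. 4 ⇐ racemic allylic alcohol 3 (Sharpless kinetic resolution) ⇐ aldehyde 1 + vinylmagnesium bromide 2; 7 ⇐ alcohol 6 ⇐ ester 5.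

Assumption: 1, 2 and 5 are bought; the ee of 4 (about 95% when the resolution is stopped near 50% conversion) is raised to >99% by one recrystallisation of 4 or 11.

**Route**

Step 1
Reactants: 1 3-bromo-4,5-dimethoxybenzaldehyde; 2 vinylmagnesium bromide
Product: 3 rac-1-(3-bromo-4,5-dimethoxyphenyl)prop-2-en-1-ol
Conditions: CH2=CHMgBr (1.2 equiv, 1 M in THF), THF, −78 → 0 °C; then aq. NH4Cl
Reagents that add atoms: vinylmagnesium bromide 2, C=C[Mg]Br
Why: Grignard 1,2-addition to the aldehyde gives the racemic carbinol, and the aryl bromide does not undergo halogen–magnesium exchange with a vinyl Grignard reagent at this temperature.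

Step 2
Reactants: 3 rac-1-(3-bromo-4,5-dimethoxyphenyl)prop-2-en-1-ol
Product: 4 (R)-(3-bromo-4,5-dimethoxyphenyl)[(S)-oxiran-2-yl]methanol
Conditions: Ti(OiPr)4 (0.15 equiv), D-(−)-diisopropyl tartrate (0.18 equiv), tBuOOH (0.55 equiv, in decane), 4 Å MS, CH2Cl2, −20 °C, stopped near 50% conversion; 4 separated from unreacted (R)-alcohol by chromatography
Reagents that add atoms: tert-butyl hydroperoxide, CC(C)(C)OO
Why: Sharpless kinetic resolution: with D-(−)-diisopropyl tartrate the titanium tartrate catalyst epoxidises the (S)-alcohol much faster than the (R)-alcohol and delivers oxygen anti to the hydroxyl group (erythro product), so the carbinol centre that becomes the ArCH–O carbon of ring A is obtained enantioenriched (its descriptor changes from S to R only through a priority switch), while the configuration of the epoxide carbon is of no consequence because it is erased in step 6.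

Step 3
Reactants: 5 methyl (E)-3-(3,4,5-trimethoxyphenyl)prop-2-enoate
Product: 6 (E)-3-(3,4,5-trimethoxyphenyl)prop-2-en-1-ol
Conditions: iBu2AlH (2.3 equiv), CH2Cl2, −78 → 0 °C; aq. potassium sodium tartrate work-up
Reagents that add atoms: none
Why: Hydride 1,2-reduction of the conjugated ester by the aluminium hydride gives the allylic alcohol without touching the E alkene.

Step 4
Reactants: 6 (E)-3-(3,4,5-trimethoxyphenyl)prop-2-en-1-ol
Product: 7 5-[(E)-3-bromoprop-1-en-1-yl]-1,2,3-trimethoxybenzene
Conditions: PBr3 (0.4 equiv), Et2O, 0 °C, 30 min; used crude at once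
Reagents that add atoms: phosphorus tribromide, BrP(Br)Br
Why: Bromination of the allylic alcohol through its phosphite ester (SN2 displacement by bromide) gives the conjugated E cinnamyl bromide, which is the thermodynamic allylic isomer.

Step 5
Reactants: 4 (R)-(3-bromo-4,5-dimethoxyphenyl)[(S)-oxiran-2-yl]methanol; 7 5-[(E)-3-bromoprop-1-en-1-yl]-1,2,3-trimethoxybenzene
Product: 8 (S)-2-[(R)-(3-bromo-4,5-dimethoxyphenyl){[(E)-3-(3,4,5-trimethoxyphenyl)prop-2-en-1-yl]oxy}methyl]oxirane
Conditions: NaH (1.3 equiv), Bu4NI (5 mol%), 7 (1.3 equiv, present from the start), THF/DMF 4:1, −20 → 0 °C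
Reagents that add atoms: none
Why: Williamson ether synthesis: the secondary sodium alkoxide is alkylated by the very reactive allylic bromide faster than it can undergo Payne rearrangement at low temperature, and no bond to either stereocentre is broken.

Step 6
Reactants: 8 (S)-2-[(R)-(3-bromo-4,5-dimethoxyphenyl){[(E)-3-(3,4,5-trimethoxyphenyl)prop-2-en-1-yl]oxy}methyl]oxirane
Product: 11 (1S,3aR,4S,6aR)-1-(3-bromo-4,5-dimethoxyphenyl)-4-(3,4,5-trimethoxyphenyl)tetrahydro-1H,3H-furo[3,4-c]furan, via benzyltitanium alkoxide 9 (not isolated), via benzylic iodide 10 (not isolated)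
Conditions: Cp2TiCl2 (2.5 equiv), Zn dust (5 equiv), THF, rt (green Cp2TiCl solution added dropwise to 8); then I2 (1.2 equiv), THF, rt → 60 °C
Reagents that add atoms: none
Why: Nugent–RajanBabu radical cascade with polar crossover: Cp2TiCl opens the epoxide homolytically to the secondary β-titanoxy radical (erasing the epoxide centre), which closes ring A by 5-exo-trig addition to the styrenyl alkene through a chair-like Beckwith–Houk transition state that puts the new C–C bond trans to the aryl group on the neighbouring carbon and cis to the CH2O–Ti arm, after which the benzylic radical is captured as benzyltitanium 9, iodinolysed to iodide 10, and the trimethoxyphenyl-stabilised benzylic cation is trapped by the titanium alkoxide oxygen on the convex face to close ring B with its aryl group exo, so all three new stereocentres follow from the single carbinol centre of 8.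

Step 7
Reactants: 11 (1S,3aR,4S,6aR)-1-(3-bromo-4,5-dimethoxyphenyl)-4-(3,4,5-trimethoxyphenyl)tetrahydro-1H,3H-furo[3,4-c]furan
Product: 12 5-[(1S,3aR,4S,6aR)-4-(3,4,5-trimethoxyphenyl)tetrahydro-1H,3H-furo[3,4-c]furan-1-yl]-2,3-dimethoxyphenol
Conditions: Pd2(dba)3 (2 mol%), tBuXPhos (2-di-tert-butylphosphino-2',4',6'-triisopropylbiphenyl, 8 mol%), KOH (4 equiv), 1,4-dioxane/H2O 1:1, 100 °C; then 1 M HCl to pH 5
Reagents that add atoms: potassium hydroxide, [K+].[OH-]
Why: Palladium-catalysed hydroxylation of an aryl bromide (Buchwald-type C–O coupling): zerovalent palladium inserts into the C–Br bond, hydroxide replaces bromide and the bulky biarylphosphine forces C–O reductive elimination, while the base-stable furofuran stereocentres are untouched.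

**Compound list**
1 | 3-bromo-4,5-dimethoxybenzaldehyde | COc1cc(C=O)cc(Br)c1OC | starting material
2 | vinylmagnesium bromide | C=C[Mg]Br | starting material
3 | rac-1-(3-bromo-4,5-dimethoxyphenyl)prop-2-en-1-ol | COc1cc(C(O)C=C)cc(Br)c1OC | intermediate
4 | (R)-(3-bromo-4,5-dimethoxyphenyl)[(S)-oxiran-2-yl]methanol | COc1cc([C@@H](O)[C@@H]2CO2)cc(Br)c1OC | intermediate
5 | methyl (E)-3-(3,4,5-trimethoxyphenyl)prop-2-enoate | COC(=O)/C=C/c1cc(OC)c(OC)c(OC)c1 | starting material
6 | (E)-3-(3,4,5-trimethoxyphenyl)prop-2-en-1-ol | OC/C=C/c1cc(OC)c(OC)c(OC)c1 | intermediate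
7 | 5-[(E)-3-bromoprop-1-en-1-yl]-1,2,3-trimethoxybenzene | BrC/C=C/c1cc(OC)c(OC)c(OC)c1 | intermediate
8 | (S)-2-[(R)-(3-bromo-4,5-dimethoxyphenyl){[(E)-3-(3,4,5-trimethoxyphenyl)prop-2-en-1-yl]oxy}methyl]oxirane | COc1cc([C@@H](OC/C=C/c2cc(OC)c(OC)c(OC)c2)[C@@H]3CO3)cc(Br)c1OC | intermediate
9 | benzyltitanium alkoxide: (2S,3R,4R)-2-(3-bromo-4,5-dimethoxyphenyl)oxolane carrying CH2O–Ti(Cl)Cp2 at C3 and CH[Ti(Cl)Cp2](3,4,5-trimethoxyphenyl) at C4, both epimers at the benzylic carbon | COc1cc([C@H]2OC[C@H](C([Ti+2]Cl)c3cc(OC)c(OC)c(OC)c3)[C@@H]2CO[Ti+2]Cl)cc(Br)c1OC.[cH-]1cccc1.[cH-]1cccc1.[cH-]1cccc1.[cH-]1cccc1 | intermediate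
10 | benzylic iodide: (2S,3R,4R)-2-(3-bromo-4,5-dimethoxyphenyl)oxolane carrying CH2O–Ti(Cl)Cp2 at C3 and CHI(3,4,5-trimethoxyphenyl) at C4, both epimers at the benzylic carbon | COc1cc([C@H]2OC[C@H](C(I)c3cc(OC)c(OC)c(OC)c3)[C@@H]2CO[Ti+2]Cl)cc(Br)c1OC.[cH-]1cccc1.[cH-]1cccc1 | intermediate
11 | (1S,3aR,4S,6aR)-1-(3-bromo-4,5-dimethoxyphenyl)-4-(3,4,5-trimethoxyphenyl)tetrahydro-1H,3H-furo[3,4-c]furan | COc1cc([C@H]2OC[C@H]3[C@@H]2CO[C@@H]3c2cc(OC)c(OC)c(OC)c2)cc(Br)c1OC | intermediate
12 | 5-[(1S,3aR,4S,6aR)-4-(3,4,5-trimethoxyphenyl)tetrahydro-1H,3H-furo[3,4-c]furan-1-yl]-2,3-dimethoxyphenol | COc1cc([C@H]2OC[C@H]3[C@@H]2CO[C@@H]3c2cc(OC)c(OC)c(OC)c2)cc(O)c1OC | target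

**Totals**
Total step count: 7. Longest linear sequence: 5 (steps 1, 2, 5, 6, 7).

**Three steps most likely to fail, each with a fallback**

Step 6 (cascade): the radical may be reduced by Cp2TiCl before it cyclises, the trans-fused oxolane cannot close ring B, and the iodine stage may give elimination. The fallback sets out from 8 and comes back at 11. Compound 8 is treated with Cp2TiCl (from Cp2TiCl2 and Zn, THF, rt) and quenched with dilute HCl instead of I2, so that only ring A forms and the benzyl–titanium bond is protonated. This gives [(2S,3R,4R)-2-(3-bromo-4,5-dimethoxyphenyl)-4-(3,4,5-trimethoxybenzyl)oxolan-3-yl]methanol F1. Ring B is then closed in a separate dehydrogenative step with DDQ (1.1 equiv, CH2Cl2, 0 °C → rt): hydride abstraction from the 3,4,5-trimethoxybenzyl position gives the para-methoxy-stabilised cation, which the primary alcohol captures on the convex face to give 11.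

Step 5 (etherification): the alkoxide of 4 may undergo Payne rearrangement, and bromide 7 is labile. The fallback sets out from 6 (with 4) and comes back at 8. Alcohol 6 is acetylated (Ac2O, pyridine) to (E)-3-(3,4,5-trimethoxyphenyl)prop-2-en-1-yl acetate F2. F2 is coupled with 4 by palladium-catalysed allylic etherification of the zinc alkoxide (Et2Zn 0.55 equiv, Pd(OAc)2 5 mol%, 2-(di-tert-butylphosphino)biphenyl 7.5 mol%, THF, rt). The weakly basic zinc alkoxide does not rearrange and attacks the π-allyl palladium intermediate at its unsubstituted end, giving the linear E ether 8 without bromide 7.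

Step 7 (hydroxylation): the electron-rich, ortho-substituted bromide may react slowly or undergo hydrodebromination. The fallback sets out from 11 and comes back at 12. Miyaura borylation (B2pin2, Pd(dppf)Cl2 3 mol%, KOAc, 1,4-dioxane, 85 °C) gives 2-{2,3-dimethoxy-5-[(1S,3aR,4S,6aR)-4-(3,4,5-trimethoxyphenyl)tetrahydro-1H,3H-furo[3,4-c]furan-1-yl]phenyl}-4,4,5,5-tetramethyl-1,3,2-dioxaborolane F3. Oxidation with H2O2/NaOH (THF/H2O, 0 °C) then moves the aryl group from boron to oxygen and gives 12.

**Further compounds**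
F1 | step 6 | [(2S,3R,4R)-2-(3-bromo-4,5-dimethoxyphenyl)-4-(3,4,5-trimethoxybenzyl)oxolan-3-yl]methanol | COc1cc([C@H]2OC[C@H](Cc3cc(OC)c(OC)c(OC)c3)[C@@H]2CO)cc(Br)c1OC
F2 | step 5 | (E)-3-(3,4,5-trimethoxyphenyl)prop-2-en-1-yl acetate | CC(=O)OC/C=C/c1cc(OC)c(OC)c(OC)c1
F3 | step 7 | 2-{2,3-dimethoxy-5-[(1S,3aR,4S,6aR)-4-(3,4,5-trimethoxyphenyl)tetrahydro-1H,3H-furo[3,4-c]furan-1-yl]phenyl}-4,4,5,5-tetramethyl-1,3,2-dioxaborolane | COc1cc([C@H]2OC[C@H]3[C@@H]2CO[C@@H]3c2cc(OC)c(OC)c(OC)c2)cc(B4OC(C)(C)C(C)(C)O4)c1OC
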